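**Plan**

1. Numbering (germacrane type): C1 furanone C=O, C2 furanone CH, C3 furanone O–C=, C4(CH3)=C5, C6 (O-angelate), C7, C8 (lactone O), C9H2, C10 (CH3, ring O), C11=C13H2, C12 lactone C=O. Ring A = lactone (C7, C8, O, C12, C11), ring B = furanone (O, C3, C2, C1, C10), ring C = nine-membered ring (O, C3, C4, C5, C6, C7, C8, C9, C10).
2. Cuts, in retrosynthetic order: the angelate acyl–O6 bond and C6–H (back to the C6 ketone and the C6-epimeric carbinol); C6–C7 of ring C, with C11=C13 shifted to C7=C11 plus C13–Br; C7–C8 and O–C12 of ring A; O–C3 of ring B; C1–C2; C9–C10.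
3. Forward order: a lactate-derived dioxolanone is allylated (C9–C10). An enyne acetylide is added (C1–C2). Ring B is closed, then ring A is built as an α-(bromomethyl)butenolide, and ring C is closed last. C6 is then corrected and acylated.
4. Enabling feature: C6(O)–C7–C11(=C13H2) is a homoallylic-alcohol retron. C7 is shared by rings A and C, and C11=C13 is exocyclic on ring A. An allyl anion C13–C11=C7 locked inside a butenolide can therefore attack a C6 aldehyde. One event then closes ring C, sets C7 and creates the α-methylene lactone.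
5. Stereochemistry: C10 comes from (S)-lactic acid (self-regeneration of stereocentres). C8 comes from a chiral chromium complex. C7 comes from C8 and the short tether in the ring closure. C6 comes from peripheral hydride attack on the macrocyclic ketone. The C4=C5 Z geometry comes from (Z)-3-methylpent-2-en-4-yn-1-ol, and the angelate geometry from angelic acid.

Key step: step 12

Remark: formaldehyde is drawn as the monomer although it is generated from paraformaldehyde. Lithium, magnesium and chromium species are drawn in their simplest monomeric form.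

**Step 1**
Reactants: 1 (S)-lactic acid; 2 pivalaldehyde
Product: 3 (2S,5S)-2-tert-butyl-5-methyl-1,3-dioxolan-4-one (cis)
Conditions: p-TsOH (cat.), pentane, reflux, Dean–Stark trap; crystallisation at low temperature
Reagents that add atoms: none
Why: Acid-catalysed acetalisation with azeotropic removal of water should favour the cis isomer (tert-butyl and methyl on the same face), which is purified by crystallisation, so that the lactate centre is stored in the new acetal centre (self-regeneration of stereocentres).

**Step 2**
Reactants: 3 (2S,5S)-2-tert-butyl-5-methyl-1,3-dioxolan-4-one; 4 allyl bromide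
Product: 6 (2S,5R)-5-allyl-2-tert-butyl-5-methyl-1,3-dioxolan-4-one, via lithium enolate 5 (not isolated)
Conditions: LDA (1.05 equiv), THF, −78 °C; then 4, −78 to −30 °C
Reagents that add atoms: none
Why: Enolate alkylation, in which allyl bromide attacks the planar enolate 5 on the face opposite the tert-butyl group, sets the quaternary centre (later C10, R) and attaches C9 and C8.

**Step 3**
Reactants: 7 (Z)-3-methylpent-2-en-4-yn-1-ol
Product: 8 (Z)-tert-butyldimethyl[(3-methylpent-2-en-4-yn-1-yl)oxy]silane
Conditions: TBSCl, imidazole, CH2Cl2, 0 °C to rt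
Reagents that add atoms: tert-butyldimethylsilyl chloride, CC(C)(C)[Si](C)(C)Cl
Why: Standard silylation of a primary allylic alcohol blocks the hydroxyl group, which would otherwise quench the acetylide and later add to the activated alkyne, and leaves the Z double bond (later C4=C5) untouched.

**Step 4**
Reactants: 8 (Z)-silyl ether of the enynol; 6 (2S,5R)-5-allyl-2-tert-butyl-5-methyl-1,3-dioxolan-4-one
Product: 11 (4R,8Z)-10-(tert-butyldimethylsilyloxy)-4-hydroxy-4,8-dimethyldeca-1,8-dien-6-yn-5-one, via lithium acetylide 9 (not isolated), via lithium lactolate 10 (not isolated)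
Conditions: 8, n-BuLi (1.05 equiv), THF, −78 °C; then 6, −78 to −40 °C; AcOH quench at −78 °C
Reagents that add atoms: none
Why: 1,2-Addition of a lithium acetylide to a lactone-type carbonyl stops at the lactolate 10 at low temperature, and on the acidic quench the hemiketal opens and the hemiacetal loses pivalaldehyde to give the α-hydroxy ynone without touching the quaternary centre.

**Step 5**
Reactants: 11 α-hydroxy ynone
Product: 12 (2R)-2-allyl-5-[(2Z)-4-(tert-butyldimethylsilyloxy)but-2-en-2-yl]-2-methylfuran-3(2H)-one
Conditions: Ph3PAuCl (5 mol %), AgOTf (5 mol %), toluene, rt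
Reagents that add atoms: none
Why: Gold-catalysed 5-endo-dig cycloisomerisation of a γ-hydroxy alkynone (monovalent gold activates C2≡C3, the tertiary hydroxyl adds to C3, protodeauration follows) closes ring B as the 3(2H)-furanone with C10 unchanged.

**Step 6**
Reactants: 12 allyl furanone
Product: 14 2-{(2R)-5-[(2Z)-4-(tert-butyldimethylsilyloxy)but-2-en-2-yl]-2-methyl-3-oxo-2,3-dihydrofuran-2-yl}acetaldehyde, via diol 13 (not isolated)
Conditions: OsO4 (2 mol %), NaIO4 (4 equiv), 2,6-lutidine (2 equiv), dioxane–H2O, rt
Reagents that add atoms: osmium tetroxide, O=[Os](=O)(=O)=O; sodium periodate, [Na+].[O-]I(=O)(=O)=O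
Why: In this Lemieux–Johnson cleavage the electrophilic osmium reagent should take the isolated monosubstituted alkene before the two double bonds conjugated with the furanone carbonyl, periodate cleaves diol 13 to the C8 aldehyde, and 2,6-lutidine keeps the medium too weakly basic for β-elimination of the furanone oxygen.

**Step 7**
Reactants: 15 methyl propiolate; 16 formaldehyde
Product: 18 methyl (Z)-2-(hydroxymethyl)-3-iodoprop-2-enoate, via magnesium iodoallenolate 17 (not isolated)
Conditions: MgI2 (1.2 equiv), CH2O (from cracked paraformaldehyde), CH2Cl2, 0 °C; H2O work-up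
Reagents that add atoms: magnesium diiodide, [Mg+2].[I-].[I-]
Why: In this iodide-triggered variant of the Morita–Baylis–Hillman reaction, iodide adds to the propiolate, the allenolate 17 is trapped by formaldehyde at its α-carbon, and kinetic protonation geometry leaves iodine cis to the ester (Z), as needed for later lactonisation.

**Step 8**
Reactants: 14 C8 aldehyde; 18 methyl (Z)-2-(hydroxymethyl)-3-iodoprop-2-enoate
Product: 20 (5S)-5-({(2R)-5-[(2Z)-4-(tert-butyldimethylsilyloxy)but-2-en-2-yl]-2-methyl-3-oxo-2,3-dihydrofuran-2-yl}methyl)-3-(hydroxymethyl)furan-2(5H)-one, via hydroxy ester 19 (not isolated)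
Conditions: CrCl2 (4 equiv), NiCl2 (2 mol %), N-[2-(4-isopropyl-4,5-dihydrooxazol-2-yl)-6-methylphenyl]methanesulfonamide (4.4 equiv, the enantiomer that furnishes the 8S centre), Et3N (4.4 equiv), THF, rt; aqueous work-up
Reagents that add atoms: none
Why: In this asymmetric Nozaki–Hiyama–Kishi alkenylation the ligand-bound alkenylchromium adds only to the aldehyde, delivery to the Re face sets C8 (S) under reagent control, and the Z geometry places the new alkoxide next to the ester so that 19 lactonises and closes ring A as the butenolide.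

**Step 9**
Reactants: 20 α-(hydroxymethyl)butenolide
Product: 21 (5S)-3-(bromomethyl)-5-({(2R)-5-[(2Z)-4-(tert-butyldimethylsilyloxy)but-2-en-2-yl]-2-methyl-3-oxo-2,3-dihydrofuran-2-yl}methyl)furan-2(5H)-one
Conditions: CBr4 (1.3 equiv), PPh3 (1.1 equiv, added last), CH2Cl2, 0 °C
Reagents that add atoms: carbon tetrabromide, BrC(Br)(Br)Br
Why: The Appel reaction converts the primary allylic alcohol into the bromide under neutral conditions that spare the silyl ether and do not deprotonate the acidic C8–H of the butenolide.

**Step 10**
Reactants: 21 bromide silyl ether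
Product: 22 (5S)-3-(bromomethyl)-5-({(2R)-5-[(2Z)-4-hydroxybut-2-en-2-yl]-2-methyl-3-oxo-2,3-dihydrofuran-2-yl}methyl)furan-2(5H)-one
Conditions: aq. HF (48 %), MeCN, 0 °C
Reagents that add atoms: none
Why: Acidic fluoride desilylation is used free of amines, because the 2-(bromomethyl)enoate unit would quaternise pyridine or trialkylamines, and it leaves the bromide, both rings and the Z alkene intact.

**Step 11**
Reactants: 22 Z-allylic alcohol
Product: 23 (2Z)-3-[(5R)-5-{[(2S)-4-(bromomethyl)-5-oxo-2,5-dihydrofuran-2-yl]methyl}-5-methyl-4-oxo-4,5-dihydrofuran-2-yl]but-2-enal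
Conditions: activated MnO2 (20 equiv), CH2Cl2, rt, in the dark; used at once
Reagents that add atoms: none
Why: Heterogeneous MnO2 oxidation of an allylic alcohol is neutral, does not touch the allylic bromide and normally keeps the Z geometry of the resulting enal.

**Step 12**
Reactants: 23 bromo Z-enal
Product: 25 (6R,7S,8S,10R)-6-hydroxy-1-oxo-3,10-epoxygermacra-2,4Z,11(13)-trien-12,8-olide, via allylchromium 24 (not isolated)
Conditions: CrCl2 (10 equiv), 4 Å molecular sieves, THF, rt; 23 added by syringe pump (final concentration about 0.002 M); aqueous work-up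
Reagents that add atoms: none
Why: CrCl2 reduces the allylic C13–Br bond of 23 by two one-electron transfers to the allylchromium 24 (trivalent chromium), whose γ-carbon C7 adds to the C6 aldehyde through a closed six-membered Zimmerman–Traxler array with allyl transposition (SE2'), so that a single event makes C6–C7, pushes the ring A double bond out to C11=C13 and closes ring C. The closest known reaction type is the intramolecular Nozaki–Hiyama–Kishi allylation by which 2-(alkoxycarbonyl)allyl bromides close ten-membered germacrane rings, together with the intermolecular addition of 3-(bromomethyl)butenolides to aldehydes. Ring C closes in the 9-exo-trig mode at C6=O (10-exo-trig if the ring is counted through C1 and C2). C7 (S) is controlled by C8: the tether C9–C10–O–C3–C4=C5 is short and contains the flat O–C3–C4 unit of ring B, so it can bring C6 only to the butenolide face opposite C9 (C9–C8–C7–C6 dihedral well above 90 degrees), which gives the trans-fused lactone. C6 is controlled by the ring-locked E-type geometry of the allylchromium and by the s-trans Z-enal, whose chain end takes the equatorial site and whose chromium-bound oxygen stays on the outer rim next to C13, which leads to the anti (6R) carbinol, a centre that is reset in steps 13 and 14 so that its control is not critical. The step needs γ- over α-attack, ring closure over oligomerisation, reduction of the allylic bromide before the enal or dienone, and retention of the Z double bond, and these are secured by the cyclic transition state that only C7 can enter, by slow addition at high dilution, by the much faster reaction of divalent chromium with allylic bromides, and by the neutral, amine-free medium.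

**Step 13**
Reactants: 25 (6R)-alcohol
Product: 26 (7R,8S,10R)-1,6-dioxo-3,10-epoxygermacra-2,4Z,11(13)-trien-12,8-olide
Conditions: Dess–Martin periodinane (1.5 equiv), NaHCO3 (5 equiv), CH2Cl2, 0 °C; filtration through neutral silica, used at once
Reagents that add atoms: none
Why: The buffered Dess–Martin oxidation erases the C6 centre under neutral conditions, and C7 should hold because its hydrogen points into ring C and enolisation would place a further trigonal atom in the strained ring.

**Step 14**
Reactants: 26 C6 ketone
Product: 27 (6S,7S,8S,10R)-6-hydroxy-1-oxo-3,10-epoxygermacra-2,4Z,11(13)-trien-12,8-olide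
Conditions: CeCl3·7H2O (1.5 equiv), NaBH4 (1.0 equiv), MeOH–CH2Cl2, −78 °C
Reagents that add atoms: none
Why: The Luche reduction gives 1,2-reduction of the most electrophilic carbonyl (the C6 enone) in preference to the vinylogous ester C1 and the methylene lactone, and hydride should arrive from the outer rim because the inner face of C6=O lies over the O–C3 edge of ring B, which pushes the new hydroxyl inward and sets C6 (S).

**Step 15**
Reactants: 27 (6S)-alcohol; 28 angelic acid
Product: 30 target, (6S,7R,8S,10R)-6-angeloyloxy-1-oxo-3,10-epoxygermacra-2,4Z,11(13)-trien-12,8-olide, via mixed anhydride 29 (not isolated)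
Conditions: 28 (3 equiv), 2,4,6-trichlorobenzoyl chloride (3 equiv), Et3N (3 equiv), toluene, rt; then 27, 80 °C, no DMAP
Reagents that add atoms: none
Why: A Yamaguchi-type mixed-anhydride esterification run without a nucleophilic catalyst acylates O6 with retention at C6 and avoids the addition–elimination pathway that turns angelates into tiglates.

**Compound list**

1 | (S)-lactic acid | C[C@H](O)C(=O)O | starting material
2 | pivalaldehyde | CC(C)(C)C=O | starting material
3 | (2S,5S)-2-tert-butyl-5-methyl-1,3-dioxolan-4-one | C[C@@H]1O[C@H](C(C)(C)C)OC1=O | intermediate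
4 | allyl bromide | C=CCBr | starting material
5 | lithium enolate of 3 (not isolated) | CC1=C([O-])O[C@@H](C(C)(C)C)O1.[Li+] | intermediate
6 | (2S,5R)-5-allyl-2-tert-butyl-5-methyl-1,3-dioxolan-4-one | C[C@]1(CC=C)O[C@H](C(C)(C)C)OC1=O | intermediate
7 | (Z)-3-methylpent-2-en-4-yn-1-ol | C#C/C(C)=C\CO | starting material
8 | (Z)-tert-butyldimethyl[(3-methylpent-2-en-4-yn-1-yl)oxy]silane | C#C/C(C)=C\CO[Si](C)(C)C(C)(C)C | intermediate
9 | lithium acetylide of 8 (not isolated) | [Li+].[C-]#C/C(C)=C\CO[Si](C)(C)C(C)(C)C | intermediate
10 | lithium lactolate from 9 and 6, new centre undefined (not isolated) | C[C@]1(CC=C)O[C@H](C(C)(C)C)OC1([O-])C#C/C(C)=C\CO[Si](C)(C)C(C)(C)C.[Li+] | intermediate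
11 | (4R,8Z)-10-(tert-butyldimethylsilyloxy)-4-hydroxy-4,8-dimethyldeca-1,8-dien-6-yn-5-one | C=CC[C@@](C)(O)C(=O)C#C/C(C)=C\CO[Si](C)(C)C(C)(C)C | intermediate
12 | (2R)-2-allyl-5-[(2Z)-4-(tert-butyldimethylsilyloxy)but-2-en-2-yl]-2-methylfuran-3(2H)-one | C=CC[C@@]1(C)OC(=CC1=O)/C(C)=C\CO[Si](C)(C)C(C)(C)C | intermediate
13 | 2,3-dihydroxypropyl furanone, both C8 epimers (not isolated) | OCC(O)C[C@@]1(C)OC(=CC1=O)/C(C)=C\CO[Si](C)(C)C(C)(C)C | intermediate
14 | C8 aldehyde, (2R)-furanonyl acetaldehyde | O=CC[C@@]1(C)OC(=CC1=O)/C(C)=C\CO[Si](C)(C)C(C)(C)C | intermediate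
15 | methyl propiolate | C#CC(=O)OC | starting material
16 | formaldehyde (from paraformaldehyde) | C=O | starting material
17 | magnesium iodoallenolate (not isolated) | COC(=C=CI)O[Mg]I | intermediate
18 | methyl (Z)-2-(hydroxymethyl)-3-iodoprop-2-enoate | COC(=O)/C(CO)=C\I | intermediate
19 | (Z)-γ-hydroxy enoate, 8S (not isolated) | COC(=O)/C(CO)=C\[C@@H](O)C[C@@]1(C)OC(=CC1=O)/C(C)=C\CO[Si](C)(C)C(C)(C)C | intermediate
20 | (8S,10R)-α-(hydroxymethyl)butenolide furanone, C6 silyl ether | OCC1=C[C@H](C[C@@]2(C)OC(=CC2=O)/C(C)=C\CO[Si](C)(C)C(C)(C)C)OC1=O | intermediate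
21 | (8S,10R)-α-(bromomethyl)butenolide furanone, C6 silyl ether | BrCC1=C[C@H](C[C@@]2(C)OC(=CC2=O)/C(C)=C\CO[Si](C)(C)C(C)(C)C)OC1=O | intermediate
22 | (8S,10R)-α-(bromomethyl)butenolide furanone, free Z-allylic alcohol | BrCC1=C[C@H](C[C@@]2(C)OC(=CC2=O)/C(C)=C\CO)OC1=O | intermediate
23 | (8S,10R)-α-(bromomethyl)butenolide furanone, Z-enal | BrCC1=C[C@H](C[C@@]2(C)OC(=CC2=O)/C(C)=C\C=O)OC1=O | intermediate
24 | allylchromium dichloride from 23 (not isolated) | Cl[Cr](Cl)CC1=C[C@H](C[C@@]2(C)OC(=CC2=O)/C(C)=C\C=O)OC1=O | intermediate
25 | (6R,7S,8S,10R)-6-hydroxy-1-oxo-3,10-epoxygermacra-2,4Z,11(13)-trien-12,8-olide | C=C1C(=O)O[C@H]2C[C@@]3(C)OC(=CC3=O)/C(C)=C\[C@@H](O)[C@H]12 | intermediate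
26 | (7R,8S,10R)-1,6-dioxo-3,10-epoxygermacra-2,4Z,11(13)-trien-12,8-olide | C=C1C(=O)O[C@H]2C[C@@]3(C)OC(=CC3=O)/C(C)=C\C(=O)[C@H]12 | intermediate
27 | (6S,7S,8S,10R)-6-hydroxy-1-oxo-3,10-epoxygermacra-2,4Z,11(13)-trien-12,8-olide | C=C1C(=O)O[C@H]2C[C@@]3(C)OC(=CC3=O)/C(C)=C\[C@H](O)[C@H]12 | intermediate
28 | angelic acid, (Z)-2-methylbut-2-enoic acid | C/C=C(/C)C(=O)O | starting material
29 | angelic 2,4,6-trichlorobenzoic anhydride (not isolated) | C/C=C(/C)C(=O)OC(=O)c1c(Cl)cc(Cl)cc1Cl | intermediate
30 | target, (6S,7R,8S,10R)-6-angeloyloxy-1-oxo-3,10-epoxygermacra-2,4Z,11(13)-trien-12,8-olide | C=C1C(=O)O[C@H]2C[C@@]3(C)OC(=CC3=O)/C(C)=C\[C@H](OC(=O)/C(C)=C\C)[C@H]12 | target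

**Totals and risks**

Total step count: 15. Longest linear sequence: 13 (steps 1, 2, 4, 5, 6, 8, 9, 10, 11, 12, 13, 14, 15).

**Risk 1, step 12.** The strain of ring C may let several processes outrun closure. These are intermolecular allylation (oligomerisation), bond formation through C13 to a larger ring, and Z to E isomerisation of the enal on Lewis-acidic trivalent chromium.

The fallback makes C6–C7 intermolecularly and closes ring C at C4=C5 by ring-closing metathesis. It sets out from 6 and comes back at 30.
- The lithium acetylide of 2-methylbut-1-en-3-yne is added to 6 as in step 4 to give the isopropenyl hydroxy ynone F1.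
- Ph3PAuCl/AgOTf gives the isopropenyl allyl furanone F2.
- OsO4/NaIO4/2,6-lutidine gives the aldehyde F3.
- The coupling with 18 under the conditions of step 8 gives the hydroxymethyl butenolide F4.
- CBr4/PPh3 gives the bromide F5.
- CrCl2 and acrolein in THF give the trans, anti (6R) vinyl carbinol F6, through a chair transition state with attack opposite C9.
- A Mitsunobu esterification with 28 (DIAD, PPh3, toluene, 0 °C) on this open-chain alcohol inverts C6 and gives the (6S)-angelate triene F7.
- The second-generation Hoveyda–Grubbs catalyst in hot dilute toluene joins the vinyl and isopropenyl groups. The ring size allows only the Z alkene, and the product is 30.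

**Risk 2, step 14.** Facial selectivity at C6=O may be poor, because the outer face is flanked by C11. Conjugate reduction of the methylene lactone may compete. C11=C13 may drift into conjugation at the ketone stage. The new inward hydroxyl may add across the ring to C3.

The fallback replaces the redox inversion by a substitution. It sets out from 25 and comes back at 30. A Mitsunobu esterification of 25 with 28 (DIAD, PPh3, toluene, 0 °C to rt) inverts C6 and installs the angelate in one operation, skipping 26 and 27. This fallback makes no new compound (F0).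

**Risk 3, step 8.** The chiral chromium complex may not override the bias of the neighbouring quaternary C10 (poor facial selectivity). The β-oxygenated aldehyde may also lose the furanone oxygen by β-elimination before it couples.

The fallback sets C8 by ketone reduction and closes ring A by metathesis. It sets out from 14 and comes back at 21.
- Vinylmagnesium bromide at −78 °C gives the allylic alcohol F8 as a mixture of C8 epimers.
- Dess–Martin periodinane gives the vinyl ketone F9.
- Corey–Bakshi–Shibata reduction with (R)-2-methyl-CBS-oxazaborolidine and BH3·SMe2 gives the (8S)-allylic alcohol F10.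
- 2-(Bromomethyl)acryloyl chloride with 2,6-di-tert-butylpyridine gives the ester F11.
- The second-generation Grubbs catalyst in refluxing CH2Cl2 closes the butenolide to 21.

**Further compounds**

F1 | step 12 | (R)-4-hydroxy-4,8-dimethylnona-1,8-dien-6-yn-5-one | C=CC[C@@](C)(O)C(=O)C#CC(C)=C
F2 | step 12 | (2R)-2-allyl-2-methyl-5-(prop-1-en-2-yl)furan-3(2H)-one | C=CC[C@@]1(C)OC(=CC1=O)C(C)=C
F3 | step 12 | 2-[(2R)-2-methyl-3-oxo-5-(prop-1-en-2-yl)-2,3-dihydrofuran-2-yl]acetaldehyde | O=CC[C@@]1(C)OC(=CC1=O)C(C)=C
F4 | step 12 | (8S,10R)-α-(hydroxymethyl)butenolide isopropenyl furanone | OCC1=C[C@H](C[C@@]2(C)OC(=CC2=O)C(C)=C)OC1=O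
F5 | step 12 | (8S,10R)-α-(bromomethyl)butenolide isopropenyl furanone | BrCC1=C[C@H](C[C@@]2(C)OC(=CC2=O)C(C)=C)OC1=O
F6 | step 12 | (6R,7S,8S,10R)-vinyl carbinol α-methylene lactone | C=C1C(=O)O[C@@H](C[C@@]2(C)OC(=CC2=O)C(C)=C)[C@@H]1[C@H](O)C=C
F7 | step 12 | (6S,7R,8S,10R)-angelate triene, metathesis precursor | C=C1C(=O)O[C@@H](C[C@@]2(C)OC(=CC2=O)C(C)=C)[C@@H]1[C@@H](OC(=O)/C(C)=C\C)C=C
F0 | step 14 | none | none
F8 | step 8 | allylic alcohol, both C8 epimers | C=CC(O)C[C@@]1(C)OC(=CC1=O)/C(C)=C\CO[Si](C)(C)C(C)(C)C
F9 | step 8 | vinyl ketone | C=CC(=O)C[C@@]1(C)OC(=CC1=O)/C(C)=C\CO[Si](C)(C)C(C)(C)C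
F10 | step 8 | (8S)-allylic alcohol | C=C[C@@H](O)C[C@@]1(C)OC(=CC1=O)/C(C)=C\CO[Si](C)(C)C(C)(C)C
F11 | step 8 | (8S)-2-(bromomethyl)acrylate ester | C=C[C@@H](OC(=O)C(=C)CBr)C[C@@]1(C)OC(=CC1=O)/C(C)=C\CO[Si](C)(C)C(C)(C)C
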